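**Strategy.** The target is cut between C8 of the coumarin benzene ring and the side-chain ketone carbon C1'. Both carbons are electrophilic in their natural precursors (aryl iodide, acyl thioester), so C8 is polarity-reversed by zinc insertion into its C–I bond and joined to the thioester by a palladium-catalysed Fukuyama coupling, which forms the hindered aryl ketone in the last step under neutral conditions. The step exploits C8 lying between ring O1 and the C7 oxygen (selective iodination, chelation-stabilised arylzinc) and C1' standing at the acid oxidation level next to the C2' stereocentre, which comes intact from (R)-2-hydroxy-3-methylbutanoic acid with the 3-methylbut-2-enoate already attached.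

Key step: step 5

Remark: the stereocentre of the target is (R) (O > aryl C=O > isopropyl > H) and corresponds, with the same descriptor, to C2 of (R)-2-hydroxy-3-methylbutanoic acid, which is taken as commercial, as are umbelliferone and 3-methylbut-2-enoyl chloride.

**Route**

Step 1
Reactants: 1 umbelliferone (7-hydroxy-2H-chromen-2-one)
Product: 2 7-hydroxy-8-iodo-2H-chromen-2-one
Conditions: I2 (1.0 equiv), KI, 20% aq. NH3, 0 °C to rt; then dil. H2SO4 to pH 2
Reagents that add atoms: iodine, II
Why: Electrophilic aromatic iodination of the phenoxide, in which C8, ortho to the C7 oxygen and at the α-position of the fused bicycle (the analogue of C1 of 2-naphthol), is the most nucleophilic ring carbon, and any lactone opened by the base recloses on acidification.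

Step 2
Reactants: 2 7-hydroxy-8-iodo-2H-chromen-2-one
Product: 3 8-iodo-7-methoxy-2H-chromen-2-one
Conditions: MeI, K2CO3, acetone, reflux
Reagents that add atoms: iodomethane, CI
Why: Williamson ether synthesis, the phenoxide of 2 being methylated by SN2 attack on iodomethane while the aryl iodide and the lactone are inert to carbonate in acetone.

Step 3
Reactants: 4 (2R)-2-hydroxy-3-methylbutanoic acid; 5 3-methylbut-2-enoyl chloride
Product: 6 (2R)-3-methyl-2-[(3-methylbut-2-enoyl)oxy]butanoic acid
Conditions: 5 (2 equiv), neat, no base, 60 °C; aqueous THF work-up
Reagents that add atoms: none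
Why: Base-free O-acylation of the secondary alcohol by the acid chloride (nucleophilic acyl substitution), in which the absence of amine shuts off the vinylketene route that would deconjugate the enoate, and the C2–O bond is not broken, so the (R) configuration is retained.

Step 4
Reactants: 6 (2R)-3-methyl-2-[(3-methylbut-2-enoyl)oxy]butanoic acid
Product: 7 S-ethyl (2R)-3-methyl-2-[(3-methylbut-2-enoyl)oxy]butanethioate
Conditions: EtSH (1.5 equiv), DCC, DMAP (5 mol %), CH2Cl2, 0 °C to rt
Reagents that add atoms: ethanethiol, CCS
Why: Steglich thioesterification, in which the carbodiimide activates the carboxyl group and catalytic DMAP passes the acyl group to the thiol at 0 °C, mild enough to leave the α-acyloxy stereocentre and the poorly electrophilic β,β-dimethyl enoate untouched.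

Step 5
Reactants: 3 8-iodo-7-methoxy-2H-chromen-2-one; 7 S-ethyl (2R)-3-methyl-2-[(3-methylbut-2-enoyl)oxy]butanethioate
Product: 9 (2R)-1-(7-methoxy-2-oxo-2H-chromen-8-yl)-3-methyl-1-oxobutan-2-yl 3-methylbut-2-enoate, via (7-methoxy-2-oxo-2H-chromen-8-yl)zinc iodide 8 (not isolated)
Conditions: 3 (1.5 equiv), Zn dust (BrCH2CH2Br/TMSCl-activated), LiCl, THF, 25–40 °C, solution decanted from Zn; then 7, PdCl2(PPh3)2 (5 mol %), THF/toluene, 25 °C; aq. NH4Cl
Reagents that add atoms: none
Why: LiCl-assisted oxidative insertion of zinc into the C8–I bond reverses the polarity of C8 and gives arylzinc 8, a nucleophile mild enough to coexist with the lactone and the enoate. Pd(0) then inserts into the C(acyl)–S bond of 7, the aryl group passes from zinc to palladium (driven by the Zn–S bond) and reductive elimination forms the C8–C(=O) bond; the closest known reaction type is the Fukuyama thioester–organozinc ketone synthesis. No ring is closed and no stereocentre is created: the (R) centre at C2' is carried through because the medium is neutral and neither the acyl–palladium intermediate nor the arylzinc enolises the thioester or the product ketone. The step needs chemoselectivity for the thioester over the lactone carbonyl, the 3-methylbut-2-enoate and the newly formed ketone, which is secured because only the C–S bond undergoes oxidative addition and arylzinc halides do not add to esters or ketones at room temperature. Site selectivity is fixed by the iodine at C8, and the two flanking oxygens (O1 and the 7-OMe oxygen) that hinder this carbon also stabilise the arylzinc by coordination.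

**Compound list**

1 | umbelliferone (7-hydroxy-2H-chromen-2-one) | Oc1ccc2ccc(=O)oc2c1 | starting material
2 | 7-hydroxy-8-iodo-2H-chromen-2-one | Oc1ccc2ccc(=O)oc2c1I | intermediate
3 | 8-iodo-7-methoxy-2H-chromen-2-one | COc1ccc2ccc(=O)oc2c1I | intermediate
4 | (2R)-2-hydroxy-3-methylbutanoic acid | CC(C)[C@@H](O)C(O)=O | starting material
5 | 3-methylbut-2-enoyl chloride | CC(C)=CC(Cl)=O | starting material
6 | (2R)-3-methyl-2-[(3-methylbut-2-enoyl)oxy]butanoic acid | OC(=O)[C@H](OC(=O)C=C(C)C)C(C)C | intermediate
7 | S-ethyl (2R)-3-methyl-2-[(3-methylbut-2-enoyl)oxy]butanethioate | CCSC(=O)[C@H](OC(=O)C=C(C)C)C(C)C | intermediate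
8 | (7-methoxy-2-oxo-2H-chromen-8-yl)zinc iodide (not isolated) | COc1ccc2ccc(=O)oc2c1[Zn]I | intermediate
9 | (2R)-1-(7-methoxy-2-oxo-2H-chromen-8-yl)-3-methyl-1-oxobutan-2-yl 3-methylbut-2-enoate | COc1ccc2ccc(=O)oc2c1C(=O)[C@H](OC(=O)C=C(C)C)C(C)C | target

**Totals**

Total step count: 5
Longest linear sequence: 3 steps (1 → 2 → 3 → 9, or 4 → 6 → 7 → 9)

**Steps most likely to fail**

1. Step 5. The doubly ortho-substituted aryl group may pass too slowly from zinc to the acyl–palladium thiolate, so that protodezincation, biaryl homocoupling or decarbonylation of the acyl–palladium species outruns ketone formation; incomplete zinc insertion into the hindered iodide would add to this. The fallback sets out from 3 and 6 and comes back at 9. Palladium-catalysed stannylation of 3 with hexabutylditin (Pd(PPh3)4, toluene, 100 °C) should give 7-methoxy-8-(tributylstannyl)-2H-chromen-2-one F1, an isolable aryl nucleophile. Acid 6 with oxalyl chloride and catalytic DMF (CH2Cl2, 0 °C to rt) should give (2R)-3-methyl-2-[(3-methylbut-2-enoyl)oxy]butanoyl chloride F2. A Stille ketone synthesis of F1 with F2 (PdCl2(PPh3)2, CuI, toluene, 60 °C), again base-free, should then give 9.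

2. Step 3. The carboxyl group may be acylated in competition with the hindered secondary alcohol, leading through mixed anhydrides to self-esterification of the hydroxy acid, and acylation of the alcohol may stay incomplete without base. The fallback sets out from 4 and comes back at 6. Alkylation of the carboxylate with allyl bromide (Cs2CO3, DMF, rt) should give prop-2-en-1-yl (2R)-2-hydroxy-3-methylbutanoate F3. Steglich esterification of F3 with 3-methylbut-2-enoic acid (DCC, DMAP, CH2Cl2) should give prop-2-en-1-yl (2R)-3-methyl-2-[(3-methylbut-2-enoyl)oxy]butanoate F4. Palladium-catalysed allyl transfer to morpholine (Pd(PPh3)4, THF, rt) should then release 6 without touching the enoate.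

3. Step 4. Configuration at C2 may erode through enolisation or ketene formation of the activated α-acyloxy acyl species, and the thiol may add in conjugate fashion to the enoate. The fallback sets out from 4 and comes back at 7, reversing the order of the two acylations. Thioesterification of the free hydroxy acid 4 (EDC·HCl, HOBt, EtSH, CH2Cl2, 0 °C) should give S-ethyl (2R)-2-hydroxy-3-methylbutanethioate F5, whose activated form carries neither an α-acyloxy group nor an enoate. Acylation of the hydroxyl group of F5 with 5 (pyridine, CH2Cl2, 0 °C) should then give 7.

**Further compounds**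

F1 | step 5 | 7-methoxy-8-(tributylstannyl)-2H-chromen-2-one | COc1ccc2ccc(=O)oc2c1[Sn](CCCC)(CCCC)CCCC
F2 | step 5 | (2R)-3-methyl-2-[(3-methylbut-2-enoyl)oxy]butanoyl chloride | ClC(=O)[C@H](OC(=O)C=C(C)C)C(C)C
F3 | step 3 | prop-2-en-1-yl (2R)-2-hydroxy-3-methylbutanoate | C=CCOC(=O)[C@H](O)C(C)C
F4 | step 3 | prop-2-en-1-yl (2R)-3-methyl-2-[(3-methylbut-2-enoyl)oxy]butanoate | C=CCOC(=O)[C@H](OC(=O)C=C(C)C)C(C)C
F5 | step 4 | S-ethyl (2R)-2-hydroxy-3-methylbutanethioate | CCSC(=O)[C@H](O)C(C)C
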